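## Structural features

The target is a melampolide-type germacranolide built on a ten-membered carbocycle (C1–C10). It carries a cis-C10=C1/cis-C2=C3 dienoate whose ester carbon C14 sits on C10, a trans-4,5-epoxide with the C15 methyl on C4, and a trans-fused α-methylene-γ-lactone closed from C7 (C11–C13) onto O6. Six stereocentres stand in a row from C4 to C9 (4R,5R,6S,7R,8S,9S). O8 carries a (2S,3S)-2,3-epoxy-2-methylbutanoyl (epoxyangeloyl) group and O9 an acetyl group; O8 is cis to the C7–C11 bond, trans to O6 and trans to O9. The fragile groups are the α-methylene lactone (Michael acceptor), the 4,5-epoxide (a tertiary vinyl epoxide, prone to acid-induced transannular cyclisation) and the two different esters on neighbouring oxygens (acyl migration or translactonisation once a hydroxyl is free). The real difficulty is the medium ring with two cis alkenes and one trans-alkene-derived epoxide next to the C6–C9 stereotetrad; the cis,cis,trans-triene behind it is heat-sensitive. The key step uses the fact that C10=C1–C2=C3 plus C4–C5 at the alkene level is a cis,cis,trans-cyclodeca-1,3,5-triene. That triene is the ring-opened valence isomer of a cyclohexa-1,3-diene (ring A: C1–C4, C5, C10) cis-fused through C5–C10 to ring B (C5–C10), and ring B maps atom for atom onto shikimic acid.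

## Logic of the disconnections

27 ⇒ 26. The two C–O bonds of the 4,5-epoxide are cut. The epoxide is the most labile group and the strained trisubstituted trans C4=C5 bond is the only electron-rich alkene, so it is introduced last. This removes two stereocentres and exposes the triene. The oxygen transfer must be faster than thermal reclosure of 26, must touch only C4=C5, and must come from the face syn to O6 after the trans alkene has relaxed.

26 ⇒ 25. The transannular C5–C10 bond is reconnected, turning three π bonds into one σ bond and a cyclohexa-1,3-diene. The ten-membered ring and its alkene geometries are traded for the ring fusion of a hexalin. The forward opening must be conrotatory in the sense that turns H-5 and C9 inward, and 25 must already carry every final ester so that nothing but the epoxidation follows.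

25 ⇒ 24 ⇒ 23. The C9 acetate and the C9–H bond are removed to give the C9 ketone, which is needed as activator for the next cut. The forward reduction must deliver hydride to the β face of a hindered ketone.

23 ⇒ 20 + 21. The C1–C10 and C4–C5 bonds are cut (with a CO2 bridge restored between C1 and C4). Both end on the doubly activated C5=C10 bond, and a cycloaddition guarantees the cis fusion. Ring A with its methyl comes from a commercial pyrone. The forward step needs the methyl-bearing pyrone carbon on C5, approach from the α face, and CO2 loss without aromatisation of the dienophile.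

20 ⇒ 19 ⇒ 18. The C9 carbonyl is traced back to the allylic C9 methylene. The forward oxidation must choose C9 over the oxygenated allylic C6.

18 ⇒ 13 + 17, and 17 ⇒ 16 ⇒ 15 ⇒ 14. The C8–O acyl bond is cut at a stage where the alcohol is unhindered and no diene, ketone or epoxide is yet present. The side-chain epoxide is cut back to a Z-allylic alcohol so that its two stereocentres are set by reagent control.

13 ⇒ 12 ⇒ 10. The silyl ether on O8 and the C11=C13 bond are removed. C13 comes from formaldehyde and leaves C11 as a malonate-type carbon, which allows methylenation under near-neutral conditions.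

10 ⇒ 8 ⇒ 6 + 7. The lactone O6–C12 bond and the C7–C11 bond are cut. An SN2 displacement with inversion at the former C4 of shikimate turns the cis-3,4-diol into the trans O6/C11 pair and leaves C11 cis to O8. This demands substitution at a secondary carbon flanked by two oxygenated carbons.

6 ⇒ 5 ⇒ 4 ⇒ 2 ⇒ 1. The three hydroxyls of 1 are told apart. The cis-3,4-diol forms a cyclic orthoester, O5 is silylated, and regioselective orthoester opening puts the acetate on the pseudoaxial O3, leaving only O4 for the triflate.

## Other disconnections considered

Alternative 1: The cut is at C4–C5 and C8–C9. Heating 2-methyl-6-(methoxycarbonyl)tropone A1 with the 1,4-bis(silyloxy)diene A2 would give the exo (6+4) adduct A3, a ketone-bridged bicyclo[4.4.1]undecatriene.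
- In its favour: it is convergent, thermally allowed and suprafacial on both partners, it closes the carbocycle in one step, and the tropone ring fixes the cis,cis C10=C1–C2=C3 dienoate. On ring construction and on the thermal stability of its intermediates it is the better plan.
- Against it here: the one-carbon bridge must be excised from C4 and C9 and replaced by oxygen on both carbons (Baeyer–Villiger regiochemistry, then degradation at a quaternary carbon). C6=C7 must still be turned into the trans O6/C11 lactone. Two tropone orientations and (4+2) pathways compete. The adduct is racemic without an added chiral element.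
- Comparison: the chosen plan takes absolute configuration from shikimic acid and needs one step after ring formation; A3 would need many.

Alternative 2: The cut is at C1–C10, with C3–C8 reconnected into a cyclohexane. The potassium alkoxide of the 1,2-dialkenylcyclohexanol A4 would undergo an anionic oxy-Cope shift; the ester enolate would then expel methoxide from C1 to give the ten-membered 8-oxo dienoate A5.
- In its favour: it is a thermal, scalable ring expansion with stable products, and C4–C7 are set on a six-membered ring. Because both epoxide oxygens are placed before ring expansion, it is the equal or better of the chosen plan on control of the C4/C5 configuration and on robustness of the key step.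
- Against it here: the cis C2=C3 bond requires an axial alkenyl group or a boat-like transition state. A5 lacks O9, so a γ-acidic ketone must be α-oxygenated, and C8 must then be reduced selectively in a flexible ring. The diol must be converted to the epoxide, and C12/C13 are still at the wrong oxidation level.
- Comparison: on step economy after the key step the chosen plan is clearly shorter.

Alternative 3: The cut is at C6–O. A costunolide-synthase-type cytochrome P450 would hydroxylate the allylic C6–H of the seco acid A6 on the α face, and lactonisation would give A7, which is identical with 26.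
- In its favour: C6 and the lactone would be set without protecting groups and with enzyme-level selectivity. On that single transformation it is better than any chemical C–H oxidation.
- Against it here: A6 is far from the natural substrate (extra C2=C3, C14 ester, two acyloxy groups). The cut does not simplify the ten-membered ring, so A6 still contains the cis,cis,trans-triene that must be made some other way. An aqueous enzymatic reaction at ambient temperature invites the thermal electrocyclic closure that the chosen plan avoids by working cold.
- Comparison: the end game (epoxidation of the same triene) is the same in both plans.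

Key step: step 18

Remarks on the chemistry (assumptions):
- Germacranolide numbering is used throughout (ring C1–C10, lactone C11–C13, ester carbon C14, methyl C15); α is the face of H-7.
- The hexalin, the triene and the target are mutually consistent (cis fusion with ring A on the α face, ring-trans C4=C5, trans epoxide); no structural correction was needed.
- The silyl spectator on O8 is replaced by the final epoxyangeloyl group before irradiation, so that no deprotection or acylation has to be done on the vinyl epoxide.
- The orthoester carbon of 3 and 4 and C11 of 8–11 are epimer mixtures of no consequence.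

Step 1
Reactants: 1 shikimic acid
Product: 2 methyl shikimate
Conditions: MeOH, CSA (cat.), reflux
Reagents that add atoms: methanol, CO
Why: Fischer esterification; the three stereocentres are untouched.

Step 2
Reactants: 2 methyl shikimate
Product: 4 methyl 5-O-(tert-butyldimethylsilyl)-3,4-O-(1-methoxyethylidene)shikimate, via orthoester 3 (not isolated)
Conditions: MeC(OMe)3, CSA (cat.), MeCN, rt, evaporate; then TBSCl, imidazole, DMF, rt
Reagents that add atoms: trimethyl orthoacetate, CC(OC)(OC)OC; tert-butyldimethylsilyl chloride, CC(C)(C)[Si](C)(C)Cl
Why: Orthoester exchange picks the cis-3,4-diol (five-membered ring), leaving only O5 for silylation; imidazole neutralises the acid before the silyl chloride is added.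

Step 3
Reactants: 4 methyl 5-O-TBS-3,4-O-(1-methoxyethylidene)shikimate
Product: 5 methyl 3-O-acetyl-5-O-TBS-shikimate (4-OH free)
Conditions: AcOH/H2O/THF (4:1:1), 0 °C to rt, 30 min
Reagents that add atoms: water, O
Why: Acid hydrolysis of a cyclic orthoester of a cis-diol opens under stereoelectronic control to the ester on the (pseudo)axial oxygen, here the allylic O3, so the equatorial 4-OH is released; the product is used at once to avoid acetyl migration.

Step 4
Reactants: 5 methyl 3-O-acetyl-5-O-TBS-shikimate
Product: 6 methyl 3-O-acetyl-5-O-TBS-4-O-(trifluoromethylsulfonyl)shikimate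
Conditions: Tf2O, pyridine, CH2Cl2, −20 °C
Reagents that add atoms: triflic anhydride, O=S(=O)(C(F)(F)F)OS(=O)(=O)C(F)(F)F
Why: O-sulfonylation of the only free hydroxyl with retention at C4; the triflate is carried on crude.

Step 5
Reactants: 6 triflate; 7 tert-butyl methyl malonate
Product: 8 methyl 3-O-acetyl-5-O-TBS-4-deoxy-4-[(tert-butoxycarbonyl)(methoxycarbonyl)methyl]shikimate with inverted C4 (new C–C bond trans to O3, cis to O5)
Conditions: NaH, 15-crown-5, THF/DMF, 0 °C to rt
Reagents that add atoms: none
Why: SN2 displacement of a secondary triflate by a soft malonate anion with inversion sets C7 of the target; the equatorial leaving group has no antiperiplanar hydrogen, which disfavours E2, and the cis acetate cannot participate from the back.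

Step 6
Reactants: 8 malonate acetate
Product: 10 trans-fused lactone tert-butyl ester (cyclohexene C5=C10 bearing CO2Me, 6α,12-olide with H-6β and H-7α, 11-CO2tBu, 8β-OTBS), via hydroxy malonate 9 (not isolated)
Conditions: K2CO3, MeOH, 0 °C; then PPTS (cat.), PhMe, 60 °C
Reagents that add atoms: none
Why: Methanolysis frees O3 (O6 of the target), which lactonises onto the methyl ester rather than the hindered tert-butyl ester; O8 stays silylated, so the cis 8,12-lactone cannot form, and the all-methyl ester set makes transesterification harmless.

Step 7
Reactants: 10 lactone tert-butyl ester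
Product: 12 α-methylene lactone silyl ether (11(13)-methylene-6α,12-olide, 8β-OTBS, C5=C10 enoate), via carboxylic acid 11 (not isolated)
Conditions: TMSOTf, 2,6-lutidine, CH2Cl2, 0 °C, then H2O; (CH2O)n, Et2NH, THF, 65 °C
Reagents that add atoms: formaldehyde (as paraformaldehyde), C=O
Why: Silyl triflate cleavage of the tert-butyl ester spares the TBS ether; the malonic half-acid then undergoes Mannich condensation and decarboxylative elimination to the exocyclic methylene, which removes the C11 stereocentre and the oxidisable malonate C–H.

Step 8
Reactants: 12 α-methylene lactone silyl ether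
Product: 13 8β-hydroxy α-methylene lactone
Conditions: HF·pyridine, THF/pyridine, 0 °C to rt
Reagents that add atoms: none
Why: Fluoride-mediated desilylation under buffered, weakly acidic conditions, which avoids base-induced translactonisation to O8 and conjugate addition to the methylene lactone.

Step 9
Reactants: 14 angelic acid
Product: 15 angelyl alcohol, (Z)-2-methylbut-2-en-1-ol
Conditions: LiAlH4, Et2O, 0 °C
Reagents that add atoms: none
Why: Hydride reduction of the acid; the Z geometry is retained because no enolisable position is involved.

Step 10
Reactants: 15 angelyl alcohol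
Product: 16 (2R,3S)-2,3-epoxy-2-methylbutan-1-ol
Conditions: Ti(OiPr)4 (cat.), D-(−)-diisopropyl tartrate (cat.), t-BuOOH, 4 Å MS, CH2Cl2, −20 °C, non-aqueous work-up
Reagents that add atoms: tert-butyl hydroperoxide, CC(C)(C)OO
Why: Katsuki–Sharpless asymmetric epoxidation; the D-tartrate complex selects the alkene face that leads to the (2R,3S) epoxy alcohol, the mirror image of the L-tartrate outcome, and the cis relationship of CH2OH and the C3 methyl follows from the Z alkene.

Step 11
Reactants: 16 epoxy alcohol
Product: 17 (2S,3S)-2,3-epoxy-2-methylbutanoic acid
Conditions: RuCl3 (cat.), NaIO4, MeCN/EtOAc/H2O, 0 °C to rt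
Reagents that add atoms: water, O
Why: Ruthenium tetroxide oxidation of a primary alcohol to the acid through the aldehyde hydrate; the epoxide stereocentres are untouched (the C2 descriptor changes only by priority).

Step 12
Reactants: 13 8β-hydroxy α-methylene lactone; 17 epoxy acid
Product: 18 8β-[(2S,3S)-2,3-epoxy-2-methylbutanoyloxy] α-methylene lactone enoate
Conditions: 2,4,6-Cl3C6H2COCl, Et3N, THF, rt; then 13, DMAP, PhMe, rt
Reagents that add atoms: none
Why: Yamaguchi esterification through the mixed anhydride; the quaternary α-carbon of 17 cannot epimerise, and the C8 hydroxyl is acylated while C9 is still a methylene and the alcohol is least hindered.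

Step 13
Reactants: 18 epoxyangelate enoate
Product: 19 9α-hydroxy enoate (allylic alcohol)
Conditions: SeO2, 1,4-dioxane, 80 °C
Reagents that add atoms: selenium dioxide, O=[Se]=O
Why: Allylic hydroxylation by ene reaction and [2,3]-sigmatropic shift at the ring methylene on the fully substituted end of C5=C10; the other allylic site, C6, is a deactivated acyloxy methine, and abstraction of the pseudoaxial 9α-H anti to the axial 8β-ester should give the 9α-alcohol, whose configuration is erased in the next step.

Step 14
Reactants: 19 9α-hydroxy enoate
Product: 20 enone, the 9-oxo alkylidene β-keto ester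
Conditions: Dess–Martin periodinane, NaHCO3, CH2Cl2, 0 °C to rt
Reagents that add atoms: none
Why: Dess–Martin oxidation under buffered, base-free conditions that do not enolise the product towards the phenol; 20 is used crude.

Step 15
Reactants: 20 enone; 21 6-methyl-2H-pyran-2-one
Product: 23 cis-fused hexalin ketone (5βH,10β-CO2Me; 1,3-diene with 4-methyl; 9-oxo), via bridged lactone adduct 22 (not isolated)
Conditions: 21 (4 equiv), BHT (cat.), PhMe, sealed tube, 110 °C then 135 °C
Reagents that add atoms: none
Why: Diels–Alder addition of the pyrone to the doubly activated C5=C10 bond, then retro-Diels–Alder loss of CO2. The unsubstituted electrophilic C5 should bond to the methyl-bearing C6 of the pyrone, which is the usual orientation for 2-pyrones with acrylate-type partners and avoids vicinal quaternary centres. The trans-lactone holds the 8β-ester axial over the β face, so both bonds should form on the α face, and suprafacial addition makes the fusion cis.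

Step 16
Reactants: 23 hexalin ketone
Product: 24 9α-hydroxy hexalin
Conditions: NaBH4, CeCl3·7H2O, MeOH/THF, −78 to −40 °C
Reagents that add atoms: none
Why: Luche reduction; C4 and its methyl lie axially over the α face of ring B and roof C9, so hydride should enter from the convex β face and give the axial 9α-alcohol. The cold, cerium-buffered conditions should spare the methylene lactone, epoxy ester and β-keto ester framework.

Step 17
Reactants: 24 9α-hydroxy hexalin
Product: 25 photolysis precursor, methyl 9α-acetoxy-8β-[(2S,3S)-2,3-epoxy-2-methylbutanoyloxy]-5βH-eudesma-1,3,11(13)-trien-12,6α-olid-14-oate (cis-fused, 10β-CO2Me)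
Conditions: Ac2O, DMAP, Et3N, CH2Cl2, 0 °C to rt
Reagents that add atoms: acetic anhydride, CC(=O)OC(C)=O
Why: DMAP-catalysed acetylation; the trans-diaxial O8/O9 arrangement cannot form the cyclic orthoester needed for acyl migration, so the two esters stay in place.

Step 18
Reactants: 25 cis-fused hexalin
Product: 26 ten-membered triene, methyl 9α-acetoxy-8β-(epoxyangeloyloxy)germacra-1(10),2,4,11(13)-tetraen-12,6α-olid-14-oate (C10=C1 ring-cis, 2Z, 4E), kept as a cold solution
Conditions: hν (254 nm), degassed Et2O, −78 °C, FEP flow coil, partial conversion
Reagents that add atoms: none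
Why: Excitation of the C1=C2–C3=C4 chromophore triggers the six-electron conrotatory electrocyclic opening that cleaves the C5–C10 σ bond and leaves C10=C1, C2=C3 and C4=C5; the closest known reaction type is the provitamin D to previtamin D opening and the photochemical opening of ring-fused cyclohexa-1,3-dienes to cyclodeca-1,3,5-trienes. The ten-membered ring is released by scission of the bond shared by rings A and B, not closed end to end, so no ring-closure mode has to be met. No stereocentre is created; the new stereogenic elements are the geometries of C10=C1 and C4=C5, while C2=C3 stays cis because it lay inside the six-membered ring. Conrotation of a cis-fused diene turns one ring bond inward and the other outward, and the sense is set by the helicity of the diene: the trans-lactone locks ring B in the chair in which C9 (on C10) and H-5 (on C5) are pseudoaxial on ring A, and opening that continues this helicity turns the pseudoaxial groups inward, as H-9 and C19 do in provitamin D. This puts C9 cis to C2 and C6 trans to C3, the geometry of 26, with only a hydrogen and a ring carbon inside and the ester outside. Relief of the syn-diaxial C4/OAc and CO2Me/O8 contacts of 25 should add driving force. Because the dienoate of 26 also absorbs at 254 nm, the step is run cold, in flow and to partial conversion; the esters, epoxide and methylene lactone are transparent spectators.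

Step 19
Reactants: 26 triene
Product: 27 target, (4R,5R,6S,7R,8S,9S)-4,5-epoxide with 8-O-[(2S,3S)-epoxyangeloyl] and 9-O-acetyl groups
Conditions: DMDO (acetone, precooled, about 1 equiv of 26 assayed), Et2O, −78 to −40 °C
Reagents that add atoms: dimethyldioxirane, CC1(C)OO1
Why: Concerted dioxirane oxygen transfer to the strained, trisubstituted trans C4=C5 bond, the only electron-rich alkene (the dienoate and methylene lactone are electron-poor). After the trans alkene has turned so that H-6 eclipses the alkene plane, which relieves allylic strain with C15, the ring lies on the C7 side and the open face is the one syn to O6; peripheral attack there gives the trans (4R,5R) epoxide of the target. Working below −40 °C pre-empts thermal disrotatory reclosure.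

Compound list
1 | shikimic acid | OC(=O)C1=C[C@@H](O)[C@@H](O)[C@H](O)C1 | starting material
2 | methyl shikimate | COC(=O)C1=C[C@@H](O)[C@@H](O)[C@H](O)C1 | intermediate
3 | methyl 3,4-O-(1-methoxyethylidene)shikimate (orthoester epimers) | COC(=O)C1=C[C@@H](OC2(C)OC)[C@@H](O2)[C@H](O)C1 | intermediate
4 | methyl 5-O-TBS-3,4-O-(1-methoxyethylidene)shikimate | COC(=O)C1=C[C@@H](OC2(C)OC)[C@@H](O2)[C@H](O[Si](C)(C)C(C)(C)C)C1 | intermediate
5 | methyl 3-O-acetyl-5-O-TBS-shikimate | COC(=O)C1=C[C@@H](OC(C)=O)[C@@H](O)[C@H](O[Si](C)(C)C(C)(C)C)C1 | intermediate
6 | methyl 3-O-acetyl-5-O-TBS-4-O-triflylshikimate | COC(=O)C1=C[C@@H](OC(C)=O)[C@@H](OS(=O)(=O)C(F)(F)F)[C@H](O[Si](C)(C)C(C)(C)C)C1 | intermediate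
7 | tert-butyl methyl malonate | COC(=O)CC(=O)OC(C)(C)C | starting material
8 | C4-inverted malonate acetate (C11 epimers) | COC(=O)C1=C[C@@H](OC(C)=O)[C@H](C(C(=O)OC)C(=O)OC(C)(C)C)[C@H](O[Si](C)(C)C(C)(C)C)C1 | intermediate
9 | hydroxy malonate (C11 epimers) | COC(=O)C1=C[C@@H](O)[C@H](C(C(=O)OC)C(=O)OC(C)(C)C)[C@H](O[Si](C)(C)C(C)(C)C)C1 | intermediate
10 | trans-lactone tert-butyl ester, 8β-OTBS (C11 epimers) | CC(C)(C)OC(=O)C1C(=O)O[C@H]2[C@H]1[C@H](O[Si](C)(C)C(C)(C)C)CC(C(=O)OC)=C2 | intermediate
11 | trans-lactone 11-carboxylic acid, 8β-OTBS | OC(=O)C1C(=O)O[C@H]2[C@H]1[C@H](O[Si](C)(C)C(C)(C)C)CC(C(=O)OC)=C2 | intermediate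
12 | α-methylene trans-lactone, 8β-OTBS | C=C1C(=O)O[C@H]2[C@H]1[C@H](O[Si](C)(C)C(C)(C)C)CC(C(=O)OC)=C2 | intermediate
13 | α-methylene trans-lactone, 8β-OH | C=C1C(=O)O[C@H]2[C@H]1[C@H](O)CC(C(=O)OC)=C2 | intermediate
14 | angelic acid | C/C=C(/C)C(=O)O | starting material
15 | angelyl alcohol | C/C=C(/C)CO | intermediate
16 | (2R,3S)-2,3-epoxy-2-methylbutan-1-ol | OC[C@@]1(C)O[C@H]1C | intermediate
17 | (2S,3S)-2,3-epoxy-2-methylbutanoic acid | OC(=O)[C@@]1(C)O[C@H]1C | intermediate
18 | 8β-epoxyangelate α-methylene lactone enoate | C=C1C(=O)O[C@H]2[C@H]1[C@H](OC(=O)[C@@]3(C)O[C@H]3C)CC(C(=O)OC)=C2 | intermediate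
19 | 9α-hydroxy enoate | C=C1C(=O)O[C@H]2[C@H]1[C@H](OC(=O)[C@@]3(C)O[C@H]3C)[C@@H](O)C(C(=O)OC)=C2 | intermediate
20 | 9-oxo enone (alkylidene β-keto ester) | C=C1C(=O)O[C@H]2[C@H]1[C@H](OC(=O)[C@@]3(C)O[C@H]3C)C(=O)C(C(=O)OC)=C2 | intermediate
21 | 6-methyl-2H-pyran-2-one | CC1=CC=CC(=O)O1 | starting material
22 | bridged lactone cycloadduct (endo/exo at C1 and C4 open) | C=C1C(=O)O[C@H]2[C@H]1[C@H](OC(=O)[C@@]3(C)O[C@H]3C)C(=O)[C@@]4(C(=O)OC)C5C=CC(C)(OC5=O)[C@@H]24 | intermediate
23 | cis-fused hexalin 9-ketone | C=C1C(=O)O[C@H]2[C@H]1[C@H](OC(=O)[C@@]3(C)O[C@H]3C)C(=O)[C@@]4(C(=O)OC)C=CC=C(C)[C@@H]24 | intermediate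
24 | cis-fused hexalin 9α-alcohol | C=C1C(=O)O[C@H]2[C@H]1[C@H](OC(=O)[C@@]3(C)O[C@H]3C)[C@@H](O)[C@@]4(C(=O)OC)C=CC=C(C)[C@@H]24 | intermediate
25 | cis-fused hexalin 9α-acetate (photolysis precursor) | C=C1C(=O)O[C@H]2[C@H]1[C@H](OC(=O)[C@@]3(C)O[C@H]3C)[C@@H](OC(C)=O)[C@@]4(C(=O)OC)C=CC=C(C)[C@@H]24 | intermediate
26 | ten-membered 1(10),2,4-triene lactone | C=C1C(=O)O[C@H]2[C@H]1[C@H](OC(=O)[C@@]3(C)O[C@H]3C)[C@@H](OC(C)=O)/C(C(=O)OC)=C\C=C/C(C)=C/2 | intermediate
27 | CNP0229507.6 | C=C1C(=O)O[C@H]2[C@H]1[C@H](OC(=O)[C@@]1(C)O[C@H]1C)[C@@H](OC(C)=O)/C(C(=O)OC)=C\C=C/[C@@]1(C)O[C@H]21 | target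

Total step count: 19. Longest linear sequence: 16 (steps 1–8 and 12–19 from shikimic acid); the side chain takes steps 9–11.

Least certain steps

Step 18 (key step). A photostationary state poor in 26 may be reached because the dienoate product absorbs the same light. The opening may also follow the other conrotatory sense, or 26 may reclose thermally on handling. Fallback, from 25 back to 26: run the irradiation in a closed loop in which the cold stream passes over AgNO3-impregnated silica. The strained trans alkene is held there as the silver nitrate π-complex of the triene F1, while unchanged 25 returns to the lamp. F1 is then released at −40 °C with cold aqueous NaCl/NH3 to give 26 for step 19. This changes the approach from a single pass to capture-driven conversion.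

Step 5. Substitution at a secondary carbon flanked by two oxygenated carbons may lose out to elimination or simply be too slow. Fallback, from 5 back to 10: Dess–Martin oxidation gives the 4-ketone F2. Knoevenagel condensation with 7 (TiCl4, pyridine) gives the alkylidene malonate F3. K2CO3/MeOH removes the acetate and lets O3 close onto the methyl ester, the alkene isomers equilibrating by reversible methoxide addition, to give the butenolide F4. Conjugate reduction of F4 with NaBH4, anti to the 8-silyloxy group, delivers H-7 on the α face and returns 10.

Step 13. The ene oxidation may be sluggish on the electron-poor alkene, or attack may occur at the oxygenated allylic C6. Fallback, from 18 back to 20: a singlet-oxygen Schenck ene reaction (O2, tetraphenylporphyrin, visible light) abstracts hydrogen from the group geminal to the ester and gives the 5-hydroperoxide with C9=C10, F5. Allylic hydroperoxide (Schenck) rearrangement gives the conjugated 9-hydroperoxide F6. Kornblum–DeLaMare dehydration (Ac2O, pyridine) gives 20 without passing through 19.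

Step 15. The weakly reactive pyrone may not add before the dienophile enolises and aromatises; addition with the reverse orientation or a second cycloaddition onto the new diene are further risks. Fallback, from 20 back to 23: use the far more reactive (1E,3E)-penta-1,3-dien-1-yl acetate, whose acetoxy terminus should bond to C10, to give the 1-acetoxy cyclohexene adduct F7. A zerovalent palladium catalyst, Pd(PPh3)4, with Et3N then effects 1,4-elimination of acetic acid through the π-allyl complex to give 23.

Step 16. Hydride may be delivered to the α face, giving the 9β-epimer, because the β face carries the axial ester on C10 and the axial acyloxy group on C8; conjugate reduction of the methylene lactone is a lesser risk. Fallback, from 19 back to 25: keep the 9α configuration set in step 13. Acetylate 19 to the 9α-acetoxy enoate F8, add 21 under high pressure (13–15 kbar, CH2Cl2) to give the bridged lactone F9, and extrude CO2 thermally to reach 25, bypassing the ketone altogether.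

Step 19. Oxygen transfer may occur before the trans alkene has relaxed, which would give the 4,5-diastereomer. It may also be outrun by thermal reclosure, or the oxidant may be consumed by the diene of unchanged 25. Fallback, from 26 to 27: switch from conformational control to reagent control with the dioxirane of the matching enantiomer of the fructose-derived ketone (Shi epoxidation, Oxone, buffered, −10 °C), for which trans-trisubstituted alkenes are the best substrates. This fallback makes no new compound (F0).

Further compounds
F1 | step 18 | silver nitrate π-complex of triene 26 | C=C1C(=O)O[C@H]2[C@H]1[C@H](OC(=O)[C@@]3(C)O[C@H]3C)[C@@H](OC(C)=O)/C(C(=O)OC)=C\C=C/C(C)=C/2.[Ag+].[O-][N+](=O)[O-]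
F2 | step 5 | methyl 3-O-acetyl-5-O-TBS-4-oxo-shikimate (4-ketone) | COC(=O)C1=C[C@@H](OC(C)=O)C(=O)[C@H](O[Si](C)(C)C(C)(C)C)C1
F3 | step 5 | C4 alkylidene (tert-butyl methyl) malonate | COC(=O)C1=C[C@@H](OC(C)=O)C(=C(C(=O)OC)C(=O)OC(C)(C)C)[C@H](O[Si](C)(C)C(C)(C)C)C1
F4 | step 5 | 7(11)-unsaturated butenolide tert-butyl ester, 8β-OTBS | CC(C)(C)OC(=O)C1=C2[C@H](O[Si](C)(C)C(C)(C)C)CC(C(=O)OC)=C[C@H]2OC1=O
F5 | step 13 | 5-hydroperoxy-9(10)-ene isomer of 18 | C=C1C(=O)O[C@H]2[C@H]1[C@H](OC(=O)[C@@]3(C)O[C@H]3C)C=C(C(=O)OC)C2OO
F6 | step 13 | 9-hydroperoxy enoate | C=C1C(=O)O[C@H]2[C@H]1[C@H](OC(=O)[C@@]3(C)O[C@H]3C)C(OO)C(C(=O)OC)=C2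
F7 | step 15 | 1-acetoxy-4-methyl cyclohexene cycloadduct of 20 | C=C1C(=O)O[C@H]2[C@H]1[C@H](OC(=O)[C@@]3(C)O[C@H]3C)C(=O)[C@@]4(C(=O)OC)C(OC(C)=O)C=CC(C)[C@@H]24
F8 | step 16 | 9α-acetoxy enoate | C=C1C(=O)O[C@H]2[C@H]1[C@H](OC(=O)[C@@]3(C)O[C@H]3C)[C@@H](OC(C)=O)C(C(=O)OC)=C2
F9 | step 16 | bridged lactone cycloadduct of F8 | C=C1C(=O)O[C@H]2[C@H]1[C@H](OC(=O)[C@@]3(C)O[C@H]3C)[C@@H](OC(C)=O)[C@@]4(C(=O)OC)C5C=CC(C)(OC5=O)[C@@H]24
F0 | step 19 | none | none
A1 | alternative 1 | 2-methyl-6-(methoxycarbonyl)tropone | O=C1C(C)=CC=CC(C(=O)OC)=C1
A2 | alternative 1 | methyl (E,E)-3-[(tert-butyldimethylsilyloxy)methylene]-5-(tert-butyldimethylsilyloxy)pent-4-enoate | COC(=O)CC(/C=C/O[Si](C)(C)C(C)(C)C)=C\O[Si](C)(C)C(C)(C)C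
A3 | alternative 1 | exo (6+4) adduct, ketone bridge between C4 and C9 | O=C1[C@]2(C)C=CC=C(C(=O)OC)[C@H]1[C@H](O[Si](C)(C)C(C)(C)C)C(CC(=O)OC)=C[C@@H]2O[Si](C)(C)C(C)(C)C
A4 | alternative 2 | 1,2-dialkenylcyclohexanol (C3 and C8 configurations left open) | CO/C=C\C1[C@@]2(C)OC(C)(C)O[C@H]2[C@@H](O[Si](C)(C)C(C)(C)C)[C@H](CCOCc2ccc(OC)cc2)C1(O)/C=C/C(=O)OC
A5 | alternative 2 | ten-membered 8-oxo dienoate | O=C1C/C(C(=O)OC)=C\C=C/[C@@]2(C)OC(C)(C)O[C@H]2[C@@H](O[Si](C)(C)C(C)(C)C)[C@@H]1CCOCc1ccc(OC)cc1
A6 | alternative 3 | 6-deoxy seco acid (germacratetraen-12-oic acid) | C=C(C(=O)O)[C@H]1C/C=C(C)/C=C\C=C(C(=O)OC)/[C@H](OC(C)=O)[C@H]1OC(=O)[C@@]2(C)O[C@H]2C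
A7 | alternative 3 | 4,5-deoxy target, identical with 26 | C=C1C(=O)O[C@H]2[C@H]1[C@H](OC(=O)[C@@]1(C)O[C@H]1C)[C@@H](OC(C)=O)/C(C(=O)OC)=C\C=C/C(C)=C/2
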